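In a one-step world I would need a rate constant and a clock; in the summer run spent catalyst B grows while target forms, so I count turnovers.

| setting | summer | flask |
|---|---|---|
| starting material | 0.69 M | 0.69 M |
| reagent | 0.69 M | 1.38 M |
| free catalyst | 69 mM | 69 mM |
| remark | run made earlier |  |
| time |  | 1.0 h |

summer run (percent of the starting material charged)

| time / min | spent catalyst B / % | starting material / % | target / % |
|---|---|---|---|
| 1.00 | 1.7 | 92.9 | 5.5 |
| 2.00 | 2.1 | 87.2 | 9.8 |
| 3.00 | 2.9 | 84.7 | 12.1 |
| 6.00 | 4.7 | 77.5 | 18.8 |
| 12.0 | 5.5 | 69.1 | 24.7 |

(each reading ± 0.5 percentage points)

1. how much spent catalyst B the flask holds at 1.0 h, in percent of the starting material charged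
2. how much starting material the flask holds at 1.0 h, in percent of the starting material charged
3. concentration of reagent at 1.0 h, in M

I read the summer table across its rows. The last row gives 4.49 for target over spent catalyst B. I call this the turnover count N, percent of target made per percent of spent catalyst B formed, a turnover number reckoned on spent catalyst B. The third and fourth rows give 4.17 and 4.00, so the count holds roughly steady at this scatter. The last row sums to 99.3%, so I book one starting material to each target and each spent catalyst B.

Down the spent column, the last gain is 0.8 percentage points in twice the time of the gain before it, 1.8 points. I add that last gain once more and commit to 6.30%, under the 10.0% the catalyst charge allows.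

I assume reagent enters the target step and not the spent catalyst B step, so N scales with the reagent charge to 8.98. That leaves 37.1% starting material and 0.990 M reagent.

The forecast says 7.2%, 12% and 0.82 M, on the ground that “Doubling the reagent should about double the productive rate.” It holds less starting material than my figure.

The flask gives 6.04%, 29.7% and 0.977 M.

    free catalyst → spent catalyst A (k = 9.60 × 10⁻⁴ /s)
    starting material + reagent + free catalyst → target + free catalyst, rate k2*[starting material]*[reagent]*[free catalyst]/(1 + ([starting material]/sat2)) (0.270 M, k = 0.0750 /M²/s)
    starting material + target → side product (k = 1.30 × 10⁻⁴ /M/s)
    starting material + free catalyst → spent catalyst B (k = 0.00340 /M/s)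

In the flask, the target step and the spent catalyst B step have half their turnover up to the asked time behind them by 0.0643 h and 0.0572 h, and free catalyst is down to 37.8% of its charge at 0.100 h. At 1.00 h it stands at 0.113%, with 39.4% as spent catalyst A and 60.4% as spent catalyst B, and the step to side product, with half its turnover done by 0.467 h, has a net turnover of 5.82% of the starting material charged. Counted on the turnover of the target step, N in the flask is 9.66, against my 8.98.

For the neighbour charged with 0.34 M reagent, N scales to 2.21, which with my estimate of spent catalyst B reckons to 79.8% starting material and 0.244 M reagent. The computed neighbour holds 76.9% and 0.247 M.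

(The data are simulated for an exercise, and the scatter is random.)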